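The numbers of this flask were drawn at random within sensible limits; no experiment stands behind them.

The catalyst comes out of every step it enters, so its amount in this flask stays as charged, and that constant turns the partner's loss into a plain count against the decomposed reagent.

    starting material + catalyst → catalyst + open intermediate (k1 = 1.8 × 10⁵ /M/s)
    partner + catalyst + open intermediate → catalyst + product (k2 = 2.7 × 10⁸ /M²/s)
    open intermediate + capture agent → trapped intermediate (k3 = 90 /M/s)
    open intermediate → decomposed reagent (k4 = 0.14 /s)

starting material 0.50 mM; partner 0.550 mM; capture agent 0.0100 mM; catalyst 0.50 µM; time 4.0 min

- the state of affairs at 4.0 min: stopped, and by what, or still going (all of the starting material has reacted / it is still moving / no working catalyst is left / the partner has run out first)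
- share of the starting material used up at 4.0 min
- product at 4.0 min, in percent of the starting material charged

- the reaction counts as stopped when no species that holds the starting material changes by six tenths of a point or more over the second half of the time
- run time (flask): 4.0 min

Dividing the rate of partner loss by the rate of decomposition cancels the open intermediate and the clock, so the logarithm of the fraction of partner left falls in step with the decomposed reagent formed. The givens fold into the capture number, 0.482: the step 2 constant times catalyst times charged starting material, over the step 4 constant, which is the fall in that logarithm when one whole charge of starting material decomposes. It stands below one, so decomposition is expected to take the larger share.

The clock can be dropped here because the half-life of the starting material, 0.128 min, and that of the open intermediate against decomposition, 0.0825 min, are both short against 4.0 min. The capture route, at 9.00 × 10⁻⁴ /s with the capture agent as charged, is far slower than decomposition, so it is set aside.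

One number is not quite enough. With the partner held at its charge, product would be 34.7 %, but that much product spends 31.5 % of the partner, so the charge ratio of partner to starting material, 1.10, enters too. The fraction of partner left is the exponential of minus the capture number times the decomposed share, and the product is what the partner lost. Repeated passes give 29.7 %, 31.6 % and 30.9 %, so this reckoning commits to about 30.9 % product, with 71.9 % of the partner left and the starting material consumed.

The forecast gives all of the starting material has reacted, conversion 100 % and product 31 %, holding that “Product is then set by the branching of the intermediate”. The simulation gives all of the starting material has reacted, conversion 100 % and product 31.0 %.

In this flask the partner route at its charged level, 0.0743 /s, runs slower than decomposition at 0.14 /s, and the readings at 4.0 min show decomposed reagent 68.6 % beside partner left 72 %, which read back a capture number of 0.479. The neighbour flask with 2.0 × 10⁻⁴ mM of catalyst has a capture number of 0.193, one pass from which gives 16.2 % product, and that flask stands at 16.3 %.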